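The synthesis rests on disconnecting two bonds at C8: the ether bond to the phenol oxygen of ring B (the guaiacyl ring) and the C7–C8 bond to the carbinol carbon on ring A (the trimethoxyphenyl ring). C8 carries these two neighbours plus C9 and is therefore a carbene carbon in disguise. In one operation a rhodium carbene from tert-butyl diazoacetate (C9 as ester) takes up the free phenol of side-chain-silylated dihydroconiferyl alcohol, and the oxonium ylide adds to 3,4,5-trimethoxybenzaldehyde bound to a chiral zirconium BINOLate, creating both bonds and both stereocentres in the threo (7R,8R) arrangement. Ester-to-methyl conversion and desilylation finish the synthesis.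

Key step: step 2

Atom labels: C7 is the carbinol carbon, C8 the aryloxy-bearing carbon, C9 the methyl carbon (an ester carbon until step 3).

Assumption: the sense of induction of the zirconium BINOLate is not established for this substrate class; the route is written for the ligand enantiomer that delivers the drawn adduct.

Step 1
Reactants: 1 dihydroconiferyl alcohol [4-(3-hydroxypropyl)-2-methoxyphenol]
Product: 3 4-[3-(tert-butyldimethylsilyloxy)propyl]-2-methoxyphenol, via bis-silyl ether 2 (not isolated)
Conditions: TBSCl (2.3 equiv), imidazole, DMF, rt; aqueous work-up, then crude 2 with K2CO3, MeOH, rt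
Reagents that add atoms: tert-butyldimethylsilyl chloride (TBSCl), CC(C)(C)[Si](C)(C)Cl
Why: Exhaustive silylation needs no selectivity, and base-mediated methanolysis then cleaves only the aryl silyl ether, because phenoxide is by far the better leaving group, while the primary alkyl silyl ether stays (silyl protection followed by chemoselective desilylation of an aryl silyl ether).

Step 2
Reactants: 3 4-[3-(tert-butyldimethylsilyloxy)propyl]-2-methoxyphenol; 4 tert-butyl diazoacetate; 5 3,4,5-trimethoxybenzaldehyde
Product: 7 tert-butyl (2S,3R)-2-{4-[3-(tert-butyldimethylsilyloxy)propyl]-2-methoxyphenoxy}-3-hydroxy-3-(3,4,5-trimethoxyphenyl)propanoate, via oxonium ylide 6 (not isolated)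
Conditions: Rh2(OAc)4 (2 mol%), Zr(OBu)4 (15 mol%), 3,3′-Br2-BINOL (30 mol%, the enantiomer that gives (2S,3R)-7) (catalyst pre-formed, BuOH removed in vacuo), 4 Å MS, CH2Cl2, 0 °C; 5 (3 equiv) present, 4 (1.5 equiv) added by syringe pump over 8 h
Reagents that add atoms: none
Why: Proposed new method: Rh2(OAc)4 expels N2 from 4 and the electrophilic rhodium carbene is captured by the phenol oxygen of 3 to give protic oxonium ylide 6 (C8–O bond), which, as a zirconium-bound enolate, adds to aldehyde 5 activated on the BINOLate complex of tetravalent zirconium (C7–C8 bond) before the 1,2-proton shift can give the simple O–H insertion product; proton transfer then releases 7. The closest known reaction type is the aldol-type three-component trapping of alcohol- or water-derived oxonium ylides from aryldiazoacetates with aldehydes under Rh2(OAc)4 and a chiral Lewis acid, whereas an acceptor-only diazoacetate combined with a phenol has not been shown in this manifold. No ring is closed. C8 and C7 arise together in the C–C bond formation: the syn (threo) relationship is expected from a closed chair-like transition state in which the enolate oxygen and the aryloxy oxygen chelate zirconium (fixing the Z enolate geometry) and the aldehyde aryl group sits equatorial, and the absolute sense (2S,3R) from the BINOLate, which should leave only one face of the bound aldehyde open. The step needs trapping to win over proton shift, carbene dimerisation and carbonyl ylide formation, and this is served by the silyl cap on the side chain (the phenol is the only O–H, the catalyst being freed of butanol), by slow addition of 4 into excess 5, and by the aldehyde itself, whose two meta methoxy groups withdraw inductively while the flanked para methoxy group is twisted out of conjugation. The bulky tert-butyl ester further disfavours carbene dimerisation and should survive the Lewis acid.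

Step 3
Reactants: 7 tert-butyl (2S,3R)-2-{4-[3-(tert-butyldimethylsilyloxy)propyl]-2-methoxyphenoxy}-3-hydroxy-3-(3,4,5-trimethoxyphenyl)propanoate
Product: 8 (1R,2R)-2-{4-[3-(tert-butyldimethylsilyloxy)propyl]-2-methoxyphenoxy}-1-(3,4,5-trimethoxyphenyl)propane-1,3-diol
Conditions: LiAlH4, THF, 0 °C
Reagents that add atoms: none
Why: Hydride reduction of the ester to the primary alcohol (LiAlH4 ester reduction) is routine for β-hydroxy-α-aryloxy esters, and at 0 °C the aluminium alkoxide at C7 should neither undergo retro-aldol cleavage nor epimerise C8, so both centres are carried through unchanged (C8 becomes R only because the substituent priorities change).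

Step 4
Reactants: 8 (1R,2R)-2-{4-[3-(tert-butyldimethylsilyloxy)propyl]-2-methoxyphenoxy}-1-(3,4,5-trimethoxyphenyl)propane-1,3-diol
Product: 9 (2R,3R)-2-{4-[3-(tert-butyldimethylsilyloxy)propyl]-2-methoxyphenoxy}-3-hydroxy-3-(3,4,5-trimethoxyphenyl)propyl 4-methylbenzenesulfonate
Conditions: TsCl (1.1 equiv), pyridine, CH2Cl2, 0 °C
Reagents that add atoms: 4-methylbenzenesulfonyl chloride (TsCl), Cc1ccc(cc1)S(=O)(=O)Cl
Why: Sulfonylation responds strongly to steric hindrance, so the open primary C9 hydroxyl should react well before the secondary benzylic C7 hydroxyl that is flanked by ring A and the aryloxy-bearing carbon (selective monotosylation of a primary/secondary 1,3-diol), and no stereocentre is touched.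

Step 5
Reactants: 9 (2R,3R)-2-{4-[3-(tert-butyldimethylsilyloxy)propyl]-2-methoxyphenoxy}-3-hydroxy-3-(3,4,5-trimethoxyphenyl)propyl 4-methylbenzenesulfonate
Product: 10 (1R,2R)-2-{4-[3-(tert-butyldimethylsilyloxy)propyl]-2-methoxyphenoxy}-1-(3,4,5-trimethoxyphenyl)propan-1-ol
Conditions: LiEt3BH (3 equiv), THF, 0 °C to rt
Reagents that add atoms: none
Why: LiEt3BH displaces primary sulfonates by SN2 hydride transfer faster than the C7 alkoxide can close a strained four-membered ether onto C9, so C9 should become the methyl group with C7 and C8 untouched (hydride reduction of a tosylate).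

Step 6
Reactants: 10 (1R,2R)-2-{4-[3-(tert-butyldimethylsilyloxy)propyl]-2-methoxyphenoxy}-1-(3,4,5-trimethoxyphenyl)propan-1-ol
Product: 11 surinamensinol A [(1R,2R)-2-[4-(3-hydroxypropyl)-2-methoxyphenoxy]-1-(3,4,5-trimethoxyphenyl)propan-1-ol]
Conditions: Bu4NF, THF, 0 °C to rt
Reagents that add atoms: none
Why: Fluoride cleaves the Si–O bond of the primary silyl ether (fluoride-mediated desilylation) without acid, which matters because the electron-rich benzylic C7 alcohol could ionise and epimerise under acidic deprotection.

Compound list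
1 | dihydroconiferyl alcohol, 4-(3-hydroxypropyl)-2-methoxyphenol | COc1cc(CCCO)ccc1O | starting material
2 | tert-butyl{3-[4-(tert-butyldimethylsilyloxy)-3-methoxyphenyl]propoxy}dimethylsilane (bis-silyl ether) | COc1cc(CCCO[Si](C)(C)C(C)(C)C)ccc1O[Si](C)(C)C(C)(C)C | intermediate
3 | 4-[3-(tert-butyldimethylsilyloxy)propyl]-2-methoxyphenol | COc1cc(CCCO[Si](C)(C)C(C)(C)C)ccc1O | intermediate
4 | tert-butyl diazoacetate | CC(C)(C)OC(=O)C=[N+]=[N-] | starting material
5 | 3,4,5-trimethoxybenzaldehyde | COc1cc(C=O)cc(OC)c1OC | starting material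
6 | protic oxonium ylide from 3 and the carbene of 4, drawn free of rhodium | COc1cc(CCCO[Si](C)(C)C(C)(C)C)ccc1[OH+][CH-]C(=O)OC(C)(C)C | intermediate
7 | tert-butyl (2S,3R)-2-{4-[3-(tert-butyldimethylsilyloxy)propyl]-2-methoxyphenoxy}-3-hydroxy-3-(3,4,5-trimethoxyphenyl)propanoate | COc1cc(CCCO[Si](C)(C)C(C)(C)C)ccc1O[C@H](C(=O)OC(C)(C)C)[C@H](O)c1cc(OC)c(OC)c(OC)c1 | intermediate
8 | (1R,2R)-2-{4-[3-(tert-butyldimethylsilyloxy)propyl]-2-methoxyphenoxy}-1-(3,4,5-trimethoxyphenyl)propane-1,3-diol | COc1cc(CCCO[Si](C)(C)C(C)(C)C)ccc1O[C@H](CO)[C@H](O)c1cc(OC)c(OC)c(OC)c1 | intermediate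
9 | (2R,3R)-2-{4-[3-(tert-butyldimethylsilyloxy)propyl]-2-methoxyphenoxy}-3-hydroxy-3-(3,4,5-trimethoxyphenyl)propyl 4-methylbenzenesulfonate | COc1cc(CCCO[Si](C)(C)C(C)(C)C)ccc1O[C@H](COS(=O)(=O)c1ccc(C)cc1)[C@H](O)c1cc(OC)c(OC)c(OC)c1 | intermediate
10 | (1R,2R)-2-{4-[3-(tert-butyldimethylsilyloxy)propyl]-2-methoxyphenoxy}-1-(3,4,5-trimethoxyphenyl)propan-1-ol | COc1cc(CCCO[Si](C)(C)C(C)(C)C)ccc1O[C@H](C)[C@H](O)c1cc(OC)c(OC)c(OC)c1 | intermediate
11 | surinamensinol A, (1R,2R)-2-[4-(3-hydroxypropyl)-2-methoxyphenoxy]-1-(3,4,5-trimethoxyphenyl)propan-1-ol | COc1cc(CCCO)ccc1O[C@H](C)[C@H](O)c1cc(OC)c(OC)c(OC)c1 | target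

Total step count: 6. Longest linear sequence: 6 steps (1 to 11).

Steps most likely to fail

Step 2. Proton transfer within the ylide may outrun the aldol-type trapping, so that only O–H insertion occurs, or the trapping may proceed with poor syn or facial selectivity. The fallback replaces the three-component coupling by an auxiliary-controlled glycolate aldol and sets out from 3.
- Williamson alkylation of 3 with bromoacetic acid (NaH, THF) should give {4-[3-(tert-butyldimethylsilyloxy)propyl]-2-methoxyphenoxy}acetic acid F1.
- The mixed pivalic anhydride of F1 (PivCl, Et3N, THF, −20 °C) should acylate (S)-4-benzyloxazolidin-2-one in the presence of LiCl to give the N-aryloxyacetyl oxazolidinone F2.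
- The dibutylboron Z enolate of F2 (Bu2BOTf, i-Pr2NEt, CH2Cl2, −78 °C) should add to 5 through a closed chair transition state on the enolate face away from the benzyl group (Evans syn aldol) to give the syn aldol imide F3, which has the C7/C8 configuration of 7.
- LiBH4 (THF, MeOH, 0 °C) removes the auxiliary reductively, and the fallback comes back to the route at diol 8.

Step 4. Sulfonylation may not stay confined to the primary hydroxyl, and a benzylic sulfonate on the electron-rich ring A would ionise. The fallback removes the need for site selectivity by masking C7–OH before the ester is reduced, and sets out from 7.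
- TBSCl, imidazole and catalytic DMAP in DMF should give the C7-silylated ester F4.
- i-Bu2AlH (CH2Cl2, −78 to 0 °C) should reduce it to the C7-silylated primary alcohol F5, which has a single free hydroxyl.
- TsCl, Et3N and DMAP should give the C7-silylated tosylate F6.
- LiEt3BH should give the bis-silyl ether of the target F7.
- Bu4NF removes both silyl groups, and the fallback comes back at 11.

Step 5. The C7 alkoxide may displace the sulfonate intramolecularly, or hydride displacement at the β-branched carbon may be sluggish. The fallback avoids any alkoxide and replaces hydride displacement by hydrogenolysis; it sets out from 9.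
- NaI in butanone at reflux (Finkelstein exchange, neutral) should give the iodohydrin F8.
- Hydrogenolysis of the C–I bond (H2, Pd/C, Et3N, EtOAc, rt), with the amine holding back benzylic C–O cleavage, should give 10, where the route resumes.

Further compounds
F1 | step 2 | {4-[3-(tert-butyldimethylsilyloxy)propyl]-2-methoxyphenoxy}acetic acid | COc1cc(CCCO[Si](C)(C)C(C)(C)C)ccc1OCC(=O)O
F2 | step 2 | (4S)-4-benzyl-3-({4-[3-(tert-butyldimethylsilyloxy)propyl]-2-methoxyphenoxy}acetyl)-1,3-oxazolidin-2-one | COc1cc(CCCO[Si](C)(C)C(C)(C)C)ccc1OCC(=O)N1C(=O)OC[C@@H]1Cc1ccccc1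
F3 | step 2 | (4S)-4-benzyl-3-[(2S,3R)-2-{4-[3-(tert-butyldimethylsilyloxy)propyl]-2-methoxyphenoxy}-3-hydroxy-3-(3,4,5-trimethoxyphenyl)propanoyl]-1,3-oxazolidin-2-one | COc1cc(CCCO[Si](C)(C)C(C)(C)C)ccc1O[C@H](C(=O)N1C(=O)OC[C@@H]1Cc1ccccc1)[C@H](O)c1cc(OC)c(OC)c(OC)c1
F4 | step 4 | tert-butyl (2S,3R)-3-(tert-butyldimethylsilyloxy)-2-{4-[3-(tert-butyldimethylsilyloxy)propyl]-2-methoxyphenoxy}-3-(3,4,5-trimethoxyphenyl)propanoate | COc1cc(CCCO[Si](C)(C)C(C)(C)C)ccc1O[C@H](C(=O)OC(C)(C)C)[C@H](O[Si](C)(C)C(C)(C)C)c1cc(OC)c(OC)c(OC)c1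
F5 | step 4 | (2R,3R)-3-(tert-butyldimethylsilyloxy)-2-{4-[3-(tert-butyldimethylsilyloxy)propyl]-2-methoxyphenoxy}-3-(3,4,5-trimethoxyphenyl)propan-1-ol | COc1cc(CCCO[Si](C)(C)C(C)(C)C)ccc1O[C@H](CO)[C@H](O[Si](C)(C)C(C)(C)C)c1cc(OC)c(OC)c(OC)c1
F6 | step 4 | (2R,3R)-3-(tert-butyldimethylsilyloxy)-2-{4-[3-(tert-butyldimethylsilyloxy)propyl]-2-methoxyphenoxy}-3-(3,4,5-trimethoxyphenyl)propyl 4-methylbenzenesulfonate | COc1cc(CCCO[Si](C)(C)C(C)(C)C)ccc1O[C@H](COS(=O)(=O)c1ccc(C)cc1)[C@H](O[Si](C)(C)C(C)(C)C)c1cc(OC)c(OC)c(OC)c1
F7 | step 4 | tert-butyl{[(1R,2R)-2-{4-[3-(tert-butyldimethylsilyloxy)propyl]-2-methoxyphenoxy}-1-(3,4,5-trimethoxyphenyl)propyl]oxy}dimethylsilane | COc1cc(CCCO[Si](C)(C)C(C)(C)C)ccc1O[C@H](C)[C@H](O[Si](C)(C)C(C)(C)C)c1cc(OC)c(OC)c(OC)c1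
F8 | step 5 | (1R,2S)-2-{4-[3-(tert-butyldimethylsilyloxy)propyl]-2-methoxyphenoxy}-3-iodo-1-(3,4,5-trimethoxyphenyl)propan-1-ol | COc1cc(CCCO[Si](C)(C)C(C)(C)C)ccc1O[C@H](CI)[C@H](O)c1cc(OC)c(OC)c(OC)c1
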